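At late times a flask tells where its substrate went: what has reacted has left either through the catalyst toward target or by self-condensation, so what is asked is how those two ways shared it.

common to all: free catalyst 2.9 mol%; added ligand 0.20 mM; time 10 h
- gamma: substrate 10 mM (fed, over 6.0 h); coupling partner 1.05 equiv; the addition at 50 °C, then warmed to 80 °C; the feed brings no volume worth counting
- epsilon: substrate 10 mM (fed, over 6.0 h); coupling partner 1.05 equiv; all else is in the flask from the start; the feed brings no volume worth counting; temperature 80 °C
- zeta: substrate 10 mM; coupling partner 1.05 equiv; everything together at the start; temperature 80 °C
- alpha: substrate 10 mM; coupling partner 1.05 equiv (fed, over 1.5 h); all else is in the flask from the start; the feed brings no volume worth counting; temperature 80 °C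

- the best flask by amount of target, in percent of the substrate charged; "all alike" if 1.5 percentage points covers them all (gamma / epsilon / zeta / alpha / all alike)
- amount of target at the end, in percent of the substrate charged, gamma
- amount of target at the end, in percent of the substrate charged, epsilon
- amount of target at the end, in percent of the substrate charged, zeta
- amount of target at the end, in percent of the substrate charged, alpha

- in percentages every species weighs as the substrate in it: one self-condensation product counts as two
- two of one species on the left: rate k times its square, two consumed each time
- at 80 °C the constants are as listed, elsewhere as the activation energies and enthalpies make them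

    free catalyst + added ligand ⇌ idle complex, settled at all times (K1 = 7500 L mol⁻¹, ΔH1 = −51.0 kJ mol⁻¹)
    2 substrate → self-condensation product (k2 = 3.30 L mol⁻¹ min⁻¹, Ea2 = 46.0 kJ mol⁻¹)
    catalyst intermediate B → free catalyst + target (k3 = 1.46 min⁻¹, Ea3 = 107 kJ mol⁻¹)
    coupling partner + free catalyst ⇌ catalyst intermediate A (K4 = 305 L mol⁻¹, k4 = 41.2 L mol⁻¹ min⁻¹, Ea4 = 68.0 kJ mol⁻¹, ΔH4 = 47.0 kJ mol⁻¹)
    substrate + catalyst intermediate A → catalyst intermediate B (k5 = 148 L mol⁻¹ min⁻¹, Ea5 = 36.0 kJ mol⁻¹)
    (constants at 80 °C)

Two of us disputed this at the blackboard. My colleague argues by the clock. In zeta, the forward capture of coupling partner by free catalyst has a half-life of 0.97 h, with the other concentrations held at their charge. The 10 h allowed is ten times that, and the partner stands at 1.05 equiv, so on this view there is time for everything and the flasks finish alike.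

I argue by concentration. At the full substrate charge I take free catalyst entering catalyst intermediate A as the slow act of the round, because its constant at the charged partner, 0.433 min⁻¹, is smaller than those of the two other steps. This step runs back too, but its way back, 0.135 min⁻¹, is slower at that charge than the onward step from catalyst intermediate A. Taking the added ligand crudely as holding its whole charge leaves 0.0900 mM of free catalyst, so the top speed of the catalyst, zero order in substrate, is 0.0389 mM min⁻¹. Self-condensation is second order, and at the full charge it uses 0.660 mM min⁻¹, faster than that top speed. Setting the two equal gives 2.43 mM. This is the balance concentration, the substrate level at which self-condensation uses substrate just as fast as the catalyst at top speed. By this reckoning, with these charges, self-condensation leads above it and the catalyst leads below it.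

Zeta starts above it, so I expect target of the order of the balance concentration, which is 24.3% of the charge. In epsilon the feed of 0.0278 mM min⁻¹ is less than the top speed, so substrate should stay under the balance concentration and target should lie well above zeta. For gamma and alpha I reckon no number.

The forecast takes my side with its own numbers: epsilon best, with gamma 32%, epsilon 62%, zeta 31% and alpha 23%, on the ground that “batch loses most of its substrate”. For zeta it stands higher than my figure.

The simulation gives epsilon as best, with gamma 29.3%, epsilon 65.8%, zeta 29.2% and alpha 19.7%. The clock loses: epsilon stands 37 percentage points above zeta, and epsilon left for 100 h still shows 66.1%. Yet the clock's view stands between gamma and zeta, which lie 0.100 points apart, inside the margin of 1.5 points. The target in zeta amounts to 2.92 mM, against the balance concentration of 2.43 mM.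

Take the neighbour of epsilon whose dosing runs over 1.80 h instead of 6.0 h. Its feed is 0.0926 mM min⁻¹, more than the top speed. The substrate level at which self-condensation by itself would use that feed is 3.75 mM, above the balance concentration. The square of balance concentration over that level equals top speed over feed, 42.0%, and this is my share for target. That neighbour of epsilon ends with 46.0% of target.

The numbers stand for no real mixture; no experiment stands behind them.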